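## Analysis of the target

Oblongifolin B (34) is a type B polyprenylated acylphloroglucinol built on a bicyclo[3.3.1]nonane. Throughout, C1 and C5 are the prenylated bridgeheads (C1 is the one next to the CMe2 carbon C8), C9 is the bridging ketone, ring A is C1–C2–C3–C4–C5–C9 (the enolised 2,4-dione, acylated at C3 by 3,4-dihydroxybenzoyl) and ring B is C5–C6–C7–C8–C1–C9 (geranyl on C7); the same locants are used for intermediates in which the bicycle does not yet exist. There are three stereocentres, C1 (S), C5 (S) and C7 (R), but only two stereochemical elements: the quaternary bridgeheads are tied to each other by the bridge, and C7 carries its geranyl group exo, that is equatorial on the chair of ring B and turned away from ring A ("endo" means pointing under ring A). The sensitive groups are the four trisubstituted alkenes (one E-configured), which rule out hydrogenation, strong electrophiles and late protic acid (the C4 enol cyclises onto the C5 prenyl group), the catechol, which is oxidised under aerobic base, and the non-enolisable β-dicarbonyl arrays around C1 and C5, which are open to retro-Claisen cleavage. The synthesis is hard because C1 and C8 are adjacent fully substituted carbons, both carbons flanking C9 are quaternary, the absolute configuration has to be created in a skeleton without any heteroatom-bearing stereocentre, and the exo position at C7 is the one that reagents adding hydrogen to C7 do not deliver. The strategy rests on the fact that C1 lies between two oxygenated carbons, C9 and C2, as the substituted carbon of a 2-alkylresorcinol lies between its two C–O carbons. Birch reduction of such an ether leaves C1 between two enantiotopic enol ethers (C9=C5 and C2=C3), and because C6 is alpha to C7, a carbene at C6 held by a C7 ketone can reach one of them. The price is one extra bond, C6–C9, which the oxygen on C9 and the carbonyl at C7 allow to be broken again.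

## Retrosynthetic reasoning

**34 to 33 to 32 (O–H bonds).** The free acyl trione is acidic and chelating and cyclises under acid, and the free catechol does not tolerate the strong bases used earlier. The target is therefore traced back to methyl vinylogous ester 33 and its bis-silyl ether 32. The methyl group is the one the starting arene already carries on the C2 oxygen, so no step is spent on putting it on. Forward, desilylation is followed by a neutral nucleophilic demethylation.

**32 to 27 and 31 (C3–aroyl bond).** C3 is the only sp2 C–H of ring A and lies between the methoxy carbon and the C4 carbonyl, so it can be metalated once no other acidic hydrogen is left. Adding the aroyl group last keeps its ketone out of every organometallic step. Acid chloride 31 comes from 28 through 30.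

**27 to 26 and 7 (C5–prenyl bond).** With the C4 carbonyl in place, C5–H is the one hydrogen between two carbonyls. The bridge forbids inversion, so the alkylation raises no stereochemical question. It must wait until the C7 chain is complete, because before that a C6–H next to the C7 ketone, or the hydrogen alpha to the formyl group, would be removed first.

**26 to 21 and 24, and 21 back to 15 (geranyl group).** The chain is cut between C1' and C2', not at C7. The E-trisubstituted alkene then arrives finished in alkenyl iodide 24 (from alkyne 22 by syn carbometalation), and the sp3–sp2 bond is made by cross-coupling of the organozinc from iodide 21, which cannot disturb C7 or the alkene geometry. The C7–C1' bond is traced to the C7 ketone of 15 through methylene compound 16. Hydrogen is delivered to C7 of 16 from the open exo face, which puts the new carbon endo (17). The exo configuration is therefore reached under thermodynamic control at the aldehyde stage (18 to 19), the only point at which C7 is acidic. Reduction and iodination give 20 and 21.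

**15 to 14 (C4=O).** C4 is the allylic position of the C2 enol ether of 14. It is oxidised when only one prenyl group is present and before the exocyclic alkene exists.

**14 to 12 (the sacrificial bond).** Joining C6 to C9 gives the donor–acceptor cyclopropane 12. Forward, the C6–C9 bond breaks with push from the C9 oxygen and pull from the C7 carbonyl, the methyl on that oxygen is lost, and the five-membered ring C9–C1–C8–C7–C6 becomes ring B. The second enol ether (C2=C3) is the handle for C4 and must survive. For that reason the opening is run with a silyl iodide under aprotic conditions (through 13) and not with aqueous acid.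

**12 to 11 (key disconnection, C5–C6 and C6–C9).** Both bonds are cut at once, which leaves a carbene at C6 and the C5=C9 enol ether. Diazo ketone 11 has a mirror plane through C1, C4 and the side chain. A chiral copper carbene that picks one of the two enol ethers fixes C1 and C5 in a single event, with cis fusion enforced by the short tether. The C1–C8 bond is already present.

**11 to 9 to 8, and 8 to 6 and 7.** The diazo group is put on by diazo transfer to methyl ketone 9 (through 10), not by acylating a diazoalkane with an activated acid. That acid would be extremely hindered and is placed to lactonise onto an enol ether. Ketone 9 comes from alcohol 8. The C1–prenyl bond is cut to dienyl alcohol 6 and bromide 7. C1 is the doubly allylic carbon between the two enol ether oxygens and the most acidic C–H. Its alkylation creates a quaternary carbon next to CMe2, the most demanding bond formation before the key step.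

**6 to 4 to 3 to 1.** Birch reduction of 4 gives 6; the ketone is reduced in the same operation (through 5), and the alkoxide protects the side chain and later directs the lithiation. Ketone 4 comes from acid 3 by organolithium addition to the carboxylate, and 3 from 1 by two methylations (through 2). The C1–C8 bond is thus bought with the starting material, on an aromatic carbon.

## Alternatives that were turned down

**Alternative 1:** Ring B is cut at C1–C8 and C6–C7, a [4+2] retron with C7 as the acyl-bearing carbon. Forward, silyloxydiene A1 and the β,β-dimethylacryloyl imide A2 would combine under a chiral bis(oxazoline) Lewis acid of divalent copper to cyclohexene A3. A3 holds C7, the gem-dimethyl carbon, the C5 prenyl group and C9 as a silyl enol ether.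
- For it: C7 is set directly by a catalyst class with a dependable stereochemical model, and its acyl group is a handle for the geranyl chain. The chosen route reaches this centre only by equilibration.
- Against it: A2 is β,β-disubstituted, and its β carbon is the one that must become quaternary C8. This is the least reactive kind of dienophile for a chelating Lewis acid. After the cycloaddition both quaternary bridgeheads, the C1–C8 pair included, still have to be made on a flexible monocycle with only remote C7 as control element. Ring A must then be closed by double C-acylation between two hindered carbons.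
- Comparison: stronger at C7 and about equal in length if the annulation works. The chosen strategy sets C1 and C5 in the step that makes the bicycle and has the C1–C8 bond from the start, at the price of a longer end game at C7.

**Alternative 2:** The C1–C8 bond is cut as the σ bond of a [3,3] shift, with C9–O–CH2 as a temporary tether. Forward, heating the fused dihydropyran A4, alone or with a lanthanide Lewis acid, would form C1–C8 as the O–CH2 bond breaks and give A5. In A4 the vinyl ether is C1=C9–O and the allyl unit is O–CH2–C7=C8Me2.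
- For it: the most congested bond is formed intramolecularly in an ordered transition state. A5 already carries both bridgehead prenyl groups, the C9 ketone, the ring A vinylogous ester and a C7 methylene group; it corresponds to 16 with the C5 prenyl group in place. Transfer of chirality from C5 to C1 is complete.
- Against it: the single stereocentre of A4, quaternary C5 on a cross-conjugated dienone, must be made enantioselectively beforehand by an alkylative dearomatisation whose absolute control is the open question. The shift must bond to a fully substituted alkene terminus through a strained, bridged transition state. The C1 prenyl group and the dienone offer competing sigmatropic and rearomatisation paths.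
- Comparison: clearly stronger in convergence and in step count after the key step. The chosen strategy instead creates the absolute configuration in the key step itself, by a reaction type documented for this substrate class.

**Alternative 3:** Ring B is cut at C5–C6 and C1–C8, and ring A is taken as a complete, acylated and diprenylated phloroglucinol. Forward, the anion of A6, paired with a cinchona-derived quaternary ammonium cation, attacks the CH2 terminus of acyloxy enal A7 through C5. The acyloxy group leaves, and C1 closes onto the new CMe2 terminus to give A8.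
- For it: by far the shortest route. The whole skeleton except the chain beyond C1' arises in one step from an aromatic compound, with a C7 formyl group that is the same epimerisable handle as 19.
- Against it: the absolute configuration depends on a loose ion pair telling apart two enantiotopic faces at C5 of a delocalised, multiply charged nucleophile. The second conjugate addition joins quaternary C1 to a β,β-dimethyl terminus and is reversible. O-alkylation, and aldol closure of the formyl group onto C3 to a cage, compete. All later work at C7 would have to be done on the free, acidic acyl trione carrying silyl-protected catechol.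
- Comparison: stronger in step economy and convergence. The chosen route offers a catalyst-bound, covalently held carbene for the enantiotopic choice and keeps ring A masked as a methyl vinylogous ester until the last two steps.

Key step: step 7

Assumption: which antipode of the bis(oxazoline) ligand steers the copper carbene to the enol ether that leads to 12 cannot be derived on paper; the two are equally available, and the one that proves to deliver the drawn configuration is used.

## Route

Step 1
Reactants: 1 2-(2,6-dimethoxyphenyl)acetic acid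
Product: 3 2-(2,6-dimethoxyphenyl)-2-methylpropanoic acid, via monomethyl acid 2 (not isolated)
Conditions: LiN(i-Pr)2 (LDA, 2.2 equiv), THF, −78 → 0 °C; MeI (1.05 equiv); LDA (1.2 equiv), 0 °C; MeI (1.5 equiv), 0 °C → rt; aq. HCl work-up
Reagents that add atoms: iodomethane, CI
Why: Alkylation of a carboxylic acid dianion (enediolate), run twice in one flask; the benzylic carbon is the only carbon nucleophile, the ortho methoxy groups hold lithium for the second deprotonation, and no stereocentre remains.

Step 2
Reactants: 3 2-(2,6-dimethoxyphenyl)-2-methylpropanoic acid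
Product: 4 3-(2,6-dimethoxyphenyl)-3-methylbutan-2-one
Conditions: MeLi (3 equiv), Et2O, 0 °C → reflux; inverse quench into ice-cold 1 M HCl
Reagents that add atoms: methyllithium, [Li]C
Why: Addition of an organolithium to a lithium carboxylate stops at the geminal dialkoxide, which should give the methyl ketone only on work-up; the carbon added here is the future C6.

Step 3
Reactants: 4 3-(2,6-dimethoxyphenyl)-3-methylbutan-2-one
Product: 6 3-(2,6-dimethoxycyclohexa-2,5-dien-1-yl)-3-methylbutan-2-ol (racemic), via aryl carbinol 5 (not isolated)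
Conditions: Li (10 equiv), NH3(l)/THF, t-BuOH (6 equiv), −78 → −33 °C; NH4Cl(s), then evaporation of NH3
Reagents that add atoms: none
Why: Birch reduction; lithium first reduces the ketone to its alkoxide and then the 2-alkylresorcinol ether ring to the 2,5-dihydro isomer, in which both methoxy carbons stay sp2. The carbinol centre is racemic and is removed in step 5.

Step 4
Reactants: 6 3-(2,6-dimethoxycyclohexa-2,5-dien-1-yl)-3-methylbutan-2-ol; 7 1-bromo-3-methylbut-2-ene (prenyl bromide)
Product: 8 3-[2,6-dimethoxy-1-(3-methylbut-2-en-1-yl)cyclohexa-2,5-dien-1-yl]-3-methylbutan-2-ol (racemic)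
Conditions: t-BuLi (2.3 equiv), THF, −78 → −40 °C; 7 (1.2 equiv), −78 → −20 °C; aq. NaHCO3
Reagents that add atoms: none
Why: Lithiation of the doubly allylic C–H between the two enol ether oxygens of a 1,5-dimethoxycyclohexa-1,4-diene, assisted by the neighbouring lithium alkoxide, then SN2 alkylation of the cyclohexadienyl anion at its central carbon, which should give quaternary C1. The ring is still symmetric, so no new stereocentre arises.

Step 5
Reactants: 8 3-[2,6-dimethoxy-1-(3-methylbut-2-en-1-yl)cyclohexa-2,5-dien-1-yl]-3-methylbutan-2-ol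
Product: 9 3-[2,6-dimethoxy-1-(3-methylbut-2-en-1-yl)cyclohexa-2,5-dien-1-yl]-3-methylbutan-2-one
Conditions: Dess–Martin periodinane (1.3 equiv), NaHCO3 (5 equiv), CH2Cl2, 0 °C → rt
Reagents that add atoms: none
Why: Dess–Martin oxidation of a hindered secondary alcohol; the bicarbonate buffer keeps the liberated acetic acid away from the enol ethers, and the product is achiral.

Step 6
Reactants: 9 3-[2,6-dimethoxy-1-(3-methylbut-2-en-1-yl)cyclohexa-2,5-dien-1-yl]-3-methylbutan-2-one
Product: 11 1-diazo-3-[2,6-dimethoxy-1-(3-methylbut-2-en-1-yl)cyclohexa-2,5-dien-1-yl]-3-methylbutan-2-one, via trifluoroacetyl diketone 10 (not isolated)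
Conditions: LiN(SiMe3)2 (1.1 equiv), THF, −78 °C; CF3CO2CH2CF3 (1.2 equiv); concentration without acidic work-up; MeSO2N3 (1.5 equiv), Et3N (1.5 equiv), H2O (1 equiv), MeCN, rt
Reagents that add atoms: methanesulfonyl azide, CS(=O)(=O)N=[N+]=[N-]
Why: Detrifluoroacetylative diazo transfer; the ketone can be enolised only on its methyl side, the trifluoroacetyl group activates that carbon for transfer from the sulfonyl azide and is then cleaved off. Every stage is basic, which the enol ethers tolerate.

Step 7
Reactants: 11 1-diazo-3-[2,6-dimethoxy-1-(3-methylbut-2-en-1-yl)cyclohexa-2,5-dien-1-yl]-3-methylbutan-2-one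
Product: 12 (1S,2R,6R,9S)-1,5-dimethoxy-7,7-dimethyl-6-(3-methylbut-2-en-1-yl)tricyclo[4.3.0.0(2,9)]non-4-en-8-one (target locants: cyclopropane C5–C6–C9, methoxy on C9 and C2, ketone C7)
Conditions: (CuOTf)2·C6H6 (copper trifluoromethanesulfonate, CuO3SCF3, benzene complex; 5 mol %), 2,2'-(propane-2,2-diyl)bis(4-tert-butyl-4,5-dihydrooxazole) (12 mol %, enantiomer chosen for the configuration of 12), toluene, rt, slow addition of 11
Reagents that add atoms: none
Why: The copper salt (monovalent copper) bound by the C2-symmetric bis(oxazoline) takes up the diazo carbon of 11 with loss of N2 and becomes an electrophilic copper carbene at C6. This carbene adds to the C5=C9 enol ether in one concerted but asynchronous [2+1] step, bonding first to the nucleophilic carbon C5 and then to C9. The closest known reaction type is the copper–bis(oxazoline)-catalysed asymmetric intramolecular cyclopropanation of α-diazo ketones and α-diazo-β-keto sulfones tethered to the sp3 carbon of 1-alkyl-2,6-dimethoxycyclohexa-2,5-dienes. The three-membered ring C5–C6–C9 closes by the cycloaddition itself, and the five-membered ring C9–C1–C8–C7–C6 closes because the carbene is tethered to C1, in an exo mode with respect to the C5=C9 bond (C5 stays outside this ring). C1 becomes stereogenic only through the choice between the two enantiotopic enol ethers, and this choice is made by the ligand, whose tert-butyl groups block the approach of one of them to the copper-bound carbene. C5 and C9 follow from suprafacial addition to the ring face that carries the tether, and C6 from the cis fusion that a three-atom tether enforces, so the four new stereocentres are not independent and only one diastereomer can form. The step needs enantiotopic-group selectivity, and chemoselectivity against addition to the prenyl alkene, allylic C–H insertion, ylide formation at a methoxy oxygen and Wolff rearrangement. The substrate secures this because the enol ethers are its most nucleophilic π bonds and the only ones within reach of a five-membered ring closure, because the gem-dimethyl group at C8 folds the chain over the ring and leaves no α-hydrogen for a 1,2-shift, and because copper carbenes prefer cyclopropanation to C–H insertion.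

Step 8
Reactants: 12 (1S,2R,6R,9S)-1,5-dimethoxy-7,7-dimethyl-6-(3-methylbut-2-en-1-yl)tricyclo[4.3.0.0(2,9)]non-4-en-8-one
Product: 14 (1R,5R)-2-methoxy-8,8-dimethyl-1-(3-methylbut-2-en-1-yl)bicyclo[3.3.1]non-2-ene-7,9-dione, via C7 trimethylsilyl enol ether 13 (not isolated)
Conditions: Me3SiI (1.2 equiv), (Me3Si)2NH (0.2 equiv), CH2Cl2, −78 → −30 °C; then MeOH, K2CO3 (cat.), 0 °C
Reagents that add atoms: none
Why: Ring opening of a donor–acceptor cyclopropane: silylation of the C7 carbonyl pulls and the C9 methoxy group pushes, the C6–C9 bond breaks, and iodide removes the methyl group from the resulting oxocarbenium ion, which should give the C9 ketone and the C6=C7 silyl enol ether. Aprotic, amine-buffered conditions leave the C2 enol ether untouched, and methanolysis frees the C7 ketone. C1 and C5 are not involved.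

Step 9
Reactants: 14 (1R,5R)-2-methoxy-8,8-dimethyl-1-(3-methylbut-2-en-1-yl)bicyclo[3.3.1]non-2-ene-7,9-dione
Product: 15 (1R,5S)-2-methoxy-8,8-dimethyl-1-(3-methylbut-2-en-1-yl)bicyclo[3.3.1]non-2-ene-4,7,9-trione
Conditions: t-BuOOH (70 % aq., 5 equiv), Rh2(cap)4 (cap = caprolactamate; 1 mol %), K2CO3 (0.5 equiv), CH2Cl2, rt
Reagents that add atoms: tert-butyl hydroperoxide, CC(C)(C)OO
Why: Allylic C–H oxidation by tert-butylperoxy radicals; the C4–H bonds are allylic to the electron-rich enol ether and are the weakest and most electron-rich in the molecule, and the mixed peroxide formed at C4 collapses to the ketone (Kornblum–DeLaMare type). The product should be the vinylogous ester, and the carbonate buffer protects the enol ether.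

Step 10
Reactants: 15 (1R,5S)-2-methoxy-8,8-dimethyl-1-(3-methylbut-2-en-1-yl)bicyclo[3.3.1]non-2-ene-4,7,9-trione
Product: 16 (1R,5S)-2-methoxy-8,8-dimethyl-7-methylidene-1-(3-methylbut-2-en-1-yl)bicyclo[3.3.1]non-2-ene-4,9-dione
Conditions: Zn, CH2Br2, TiCl4, THF/CH2Cl2, 0 °C → rt
Reagents that add atoms: dibromomethane, BrCBr
Why: Takai–Lombardo methylenation, a non-basic reagent that responds strongly to hindrance. C7 has one quaternary neighbour, C9 lies between two bridgeheads, and the C4 carbonyl is deactivated as a vinylogous ester, so C7 should react alone and without enolisation.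

Step 11
Reactants: 16 (1R,5S)-2-methoxy-8,8-dimethyl-7-methylidene-1-(3-methylbut-2-en-1-yl)bicyclo[3.3.1]non-2-ene-4,9-dione
Product: 17 (1R,5S,7S)-7-(hydroxymethyl)-2-methoxy-8,8-dimethyl-1-(3-methylbut-2-en-1-yl)bicyclo[3.3.1]non-2-ene-4,9-dione (hydroxymethyl endo)
Conditions: 9-BBN (1.3 equiv), THF, 0 °C → rt; then NaBO3·4H2O, THF/H2O, rt
Reagents that add atoms: sodium perborate, [Na+].[O-]OB=O
Why: Anti-Markovnikov hydroboration–oxidation; 9-BBN should choose the 1,1-disubstituted alkene over the trisubstituted ones and the hindered carbonyl groups. Hydrogen reaches C7 from the exo face because the endo face is covered by ring A, so the CH2OH group is expected endo; the next step converges whichever face is attacked.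

Step 12
Reactants: 17 (1R,5S,7S)-7-(hydroxymethyl)-2-methoxy-8,8-dimethyl-1-(3-methylbut-2-en-1-yl)bicyclo[3.3.1]non-2-ene-4,9-dione
Product: 19 (1R,5S,7R)-2-methoxy-8,8-dimethyl-1-(3-methylbut-2-en-1-yl)-4,9-dioxobicyclo[3.3.1]non-2-ene-7-carbaldehyde (formyl exo), via 7-endo aldehyde 18 (not isolated)
Conditions: Dess–Martin periodinane (1.3 equiv), NaHCO3, CH2Cl2, 0 °C → rt; filtration; DBU (0.3 equiv), CH2Cl2, rt
Reagents that add atoms: none
Why: Dess–Martin oxidation, then base-mediated epimerisation through the aldehyde enolate. An endo formyl group forces ring B out of its chair, whereas the exo formyl group is equatorial on the strain-free chair–chair form, so equilibration should favour 19. C7 is the only centre that can invert, since C1 and C5 are bridgeheads.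

Step 13
Reactants: 19 (1R,5S,7R)-2-methoxy-8,8-dimethyl-1-(3-methylbut-2-en-1-yl)-4,9-dioxobicyclo[3.3.1]non-2-ene-7-carbaldehyde
Product: 20 (1R,5S,7R)-7-(hydroxymethyl)-2-methoxy-8,8-dimethyl-1-(3-methylbut-2-en-1-yl)bicyclo[3.3.1]non-2-ene-4,9-dione (hydroxymethyl exo)
Conditions: NaBH4 (0.5 equiv), MeOH/CH2Cl2 (1:1), −78 °C
Reagents that add atoms: none
Why: Chemoselective borohydride reduction; at −78 °C the aldehyde should be reduced far faster than the hindered C9 ketone or the vinylogous ester, and the low temperature prevents C7 from epimerising back.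

Step 14
Reactants: 20 (1R,5S,7R)-7-(hydroxymethyl)-2-methoxy-8,8-dimethyl-1-(3-methylbut-2-en-1-yl)bicyclo[3.3.1]non-2-ene-4,9-dione
Product: 21 (1R,5S,7R)-7-(iodomethyl)-2-methoxy-8,8-dimethyl-1-(3-methylbut-2-en-1-yl)bicyclo[3.3.1]non-2-ene-4,9-dione
Conditions: I2, PPh3, imidazole, CH2Cl2, 0 °C → rt
Reagents that add atoms: iodine, II
Why: Appel-type iodination of a primary alcohol by SN2 displacement of the oxyphosphonium group at CH2; C7 is not touched.

Step 15
Reactants: 22 6-methylhept-5-en-1-yne
Product: 24 (1E)-1-iodo-2,6-dimethylhepta-1,5-diene, via alkenyldimethylalane 23 (not isolated)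
Conditions: Me3Al (2 equiv), Cp2ZrCl2 (0.25 equiv), CH2Cl2, 0 °C → rt; then I2, THF, −30 → 0 °C
Reagents that add atoms: trimethylaluminium, C[Al](C)C; iodine, II
Why: Negishi zirconium-catalysed carboalumination; methyl and aluminium add syn across the terminal alkyne with aluminium at the terminus, and iodinolysis with retention should give the E iodide. The trisubstituted alkene is inert.

Step 16
Reactants: 21 (1R,5S,7R)-7-(iodomethyl)-2-methoxy-8,8-dimethyl-1-(3-methylbut-2-en-1-yl)bicyclo[3.3.1]non-2-ene-4,9-dione; 24 (1E)-1-iodo-2,6-dimethylhepta-1,5-diene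
Product: 26 (1R,5S,7R)-7-[(2E)-3,7-dimethylocta-2,6-dien-1-yl]-2-methoxy-8,8-dimethyl-1-(3-methylbut-2-en-1-yl)bicyclo[3.3.1]non-2-ene-4,9-dione, via alkylzinc iodide 25 (not isolated)
Conditions: Zn dust (activated), LiCl, THF, 40 °C; then 24 (1.3 equiv), PdCl2(dppf) (5 mol %), THF, 50 °C
Reagents that add atoms: none
Why: Zinc insertion into the primary C–I bond tolerates ketones, and Negishi cross-coupling of the alkylzinc with the alkenyl iodide proceeds with retention of alkene geometry. The divalent palladium precatalyst is reduced in the flask to zerovalent palladium, and the bidentate ligand favours reductive elimination over β-hydride elimination; C7 is a spectator.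

Step 17
Reactants: 26 (1R,5S,7R)-7-[(2E)-3,7-dimethylocta-2,6-dien-1-yl]-2-methoxy-8,8-dimethyl-1-(3-methylbut-2-en-1-yl)bicyclo[3.3.1]non-2-ene-4,9-dione; 7 1-bromo-3-methylbut-2-ene
Product: 27 (1R,5S,7R)-7-[(2E)-3,7-dimethylocta-2,6-dien-1-yl]-2-methoxy-8,8-dimethyl-1,5-bis(3-methylbut-2-en-1-yl)bicyclo[3.3.1]non-2-ene-4,9-dione
Conditions: LDA (1.3 equiv), THF, −78 °C; 7 (3 equiv), −78 → −30 °C
Reagents that add atoms: none
Why: Bridgehead enolate alkylation; C5–H is the only hydrogen flanked by two carbonyl groups (C4 and C9), and the lithium amide should remove it in preference to the vinyl C3–H. The bridgehead cannot invert, so the prenyl group takes the place of hydrogen.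

Step 18
Reactants: 28 3,4-dihydroxybenzoic acid
Product: 30 3,4-bis(tert-butyldimethylsilyloxy)benzoic acid, via tris-silyl derivative 29 (not isolated)
Conditions: t-BuMe2SiCl (3.5 equiv), imidazole (7 equiv), DMF, rt; then AcOH/THF/H2O (3:1:1), rt
Reagents that add atoms: tert-butyldimethylsilyl chloride, CC(C)(C)[Si](C)(C)Cl
Why: Exhaustive silylation, then selective hydrolysis of the silyl ester, which is far more labile than the aryl silyl ethers.

Step 19
Reactants: 30 3,4-bis(tert-butyldimethylsilyloxy)benzoic acid
Product: 31 3,4-bis(tert-butyldimethylsilyloxy)benzoyl chloride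
Conditions: (COCl)2 (1.5 equiv), DMF (cat.), CH2Cl2, 0 °C → rt; evaporation
Reagents that add atoms: oxalyl chloride, O=C(Cl)C(=O)Cl
Why: Acid chloride formation through the Vilsmeier-type chloroiminium species; the product is used crude.

Step 20
Reactants: 27 (1R,5S,7R)-7-[(2E)-3,7-dimethylocta-2,6-dien-1-yl]-2-methoxy-8,8-dimethyl-1,5-bis(3-methylbut-2-en-1-yl)bicyclo[3.3.1]non-2-ene-4,9-dione; 31 3,4-bis(tert-butyldimethylsilyloxy)benzoyl chloride
Product: 32 (1R,5R,7R)-3-[3,4-bis(tert-butyldimethylsilyloxy)benzoyl]-7-[(2E)-3,7-dimethylocta-2,6-dien-1-yl]-2-methoxy-8,8-dimethyl-1,5-bis(3-methylbut-2-en-1-yl)bicyclo[3.3.1]non-2-ene-4,9-dione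
Conditions: lithium 2,2,6,6-tetramethylpiperidide (2 equiv), THF, −78 °C; 31 (2.5 equiv), −78 → −40 °C
Reagents that add atoms: none
Why: Vinyl lithiation at C3 of the vinylogous ester (α to the C4 carbonyl, held by the C2 methoxy oxygen), the only acidic hydrogen left, followed by C-acylation with the aroyl chloride. The product has no acidic hydrogen and cannot react further.

Step 21
Reactants: 32 (1R,5R,7R)-3-[3,4-bis(tert-butyldimethylsilyloxy)benzoyl]-7-[(2E)-3,7-dimethylocta-2,6-dien-1-yl]-2-methoxy-8,8-dimethyl-1,5-bis(3-methylbut-2-en-1-yl)bicyclo[3.3.1]non-2-ene-4,9-dione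
Product: 33 (1R,5R,7R)-3-(3,4-dihydroxybenzoyl)-7-[(2E)-3,7-dimethylocta-2,6-dien-1-yl]-2-methoxy-8,8-dimethyl-1,5-bis(3-methylbut-2-en-1-yl)bicyclo[3.3.1]non-2-ene-4,9-dione
Conditions: Bu4NF (2.5 equiv), AcOH (2.5 equiv), THF, 0 °C, argon
Reagents that add atoms: none
Why: Fluoride cleavage of the aryl silyl ethers; the acetic acid buffer keeps the catechol protonated and the medium mild enough for the alkenes and the vinylogous ester.

Step 22
Reactants: 33 (1R,5R,7R)-3-(3,4-dihydroxybenzoyl)-7-[(2E)-3,7-dimethylocta-2,6-dien-1-yl]-2-methoxy-8,8-dimethyl-1,5-bis(3-methylbut-2-en-1-yl)bicyclo[3.3.1]non-2-ene-4,9-dione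
Product: 34 oblongifolin B, (1S,5S,7R)-3-(3,4-dihydroxybenzoyl)-7-[(2E)-3,7-dimethylocta-2,6-dien-1-yl]-4-hydroxy-8,8-dimethyl-1,5-bis(3-methylbut-2-en-1-yl)bicyclo[3.3.1]non-3-ene-2,9-dione
Conditions: LiCl (10 equiv), DMSO (degassed), 120 °C, argon; dilute aq. HCl to pH 4, 0 °C
Reagents that add atoms: none
Why: Krapcho-type SN2 demethylation: chloride attacks the methyl group and the leaving group is the stabilised enolate of the acyl trione. The neutral conditions spare the prenyl and geranyl groups, and the weakly acidic cold work-up avoids cyclisation of the enol onto a prenyl group.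

## Compound list

1 | 2-(2,6-dimethoxyphenyl)acetic acid | COc1cccc(OC)c1CC(=O)O | starting material
2 | 2-(2,6-dimethoxyphenyl)propanoic acid (racemic, present as its lithium salt) | COc1cccc(OC)c1C(C)C(=O)O | intermediate
3 | 2-(2,6-dimethoxyphenyl)-2-methylpropanoic acid | COc1cccc(OC)c1C(C)(C)C(=O)O | intermediate
4 | 3-(2,6-dimethoxyphenyl)-3-methylbutan-2-one | COc1cccc(OC)c1C(C)(C)C(C)=O | intermediate
5 | 3-(2,6-dimethoxyphenyl)-3-methylbutan-2-ol (racemic, present as its lithium alkoxide) | COc1cccc(OC)c1C(C)(C)C(C)O | intermediate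
6 | 3-(2,6-dimethoxycyclohexa-2,5-dien-1-yl)-3-methylbutan-2-ol (racemic) | COC1=CCC=C(OC)C1C(C)(C)C(C)O | intermediate
7 | 1-bromo-3-methylbut-2-ene (prenyl bromide) | CC(C)=CCBr | starting material
8 | 3-[2,6-dimethoxy-1-(3-methylbut-2-en-1-yl)cyclohexa-2,5-dien-1-yl]-3-methylbutan-2-ol (racemic) | COC1=CCC=C(OC)C1(CC=C(C)C)C(C)(C)C(C)O | intermediate
9 | 3-[2,6-dimethoxy-1-(3-methylbut-2-en-1-yl)cyclohexa-2,5-dien-1-yl]-3-methylbutan-2-one | COC1=CCC=C(OC)C1(CC=C(C)C)C(C)(C)C(C)=O | intermediate
10 | 5-[2,6-dimethoxy-1-(3-methylbut-2-en-1-yl)cyclohexa-2,5-dien-1-yl]-1,1,1-trifluoro-5-methylhexane-2,4-dione | COC1=CCC=C(OC)C1(CC=C(C)C)C(C)(C)C(=O)CC(=O)C(F)(F)F | intermediate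
11 | 1-diazo-3-[2,6-dimethoxy-1-(3-methylbut-2-en-1-yl)cyclohexa-2,5-dien-1-yl]-3-methylbutan-2-one | COC1=CCC=C(OC)C1(CC=C(C)C)C(C)(C)C(=O)C=[N+]=[N-] | intermediate
12 | (1S,2R,6R,9S)-1,5-dimethoxy-7,7-dimethyl-6-(3-methylbut-2-en-1-yl)tricyclo[4.3.0.0(2,9)]non-4-en-8-one | COC1=CC[C@@H]2[C@@H]3C(=O)C(C)(C)[C@@]1(CC=C(C)C)[C@]23OC | intermediate
13 | (1R,5R)-2-methoxy-8,8-dimethyl-1-(3-methylbut-2-en-1-yl)-7-(trimethylsilyloxy)bicyclo[3.3.1]nona-2,6-dien-9-one | C[Si](C)(C)OC1=C[C@@H]2C(=O)[C@@](CC=C(C)C)(C(OC)=CC2)C1(C)C | intermediate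
14 | (1R,5R)-2-methoxy-8,8-dimethyl-1-(3-methylbut-2-en-1-yl)bicyclo[3.3.1]non-2-ene-7,9-dione | O=C1C[C@@H]2C(=O)[C@@](CC=C(C)C)(C(OC)=CC2)C1(C)C | intermediate
15 | (1R,5S)-2-methoxy-8,8-dimethyl-1-(3-methylbut-2-en-1-yl)bicyclo[3.3.1]non-2-ene-4,7,9-trione | O=C1C[C@@H]2C(=O)[C@@](CC=C(C)C)(C(OC)=CC2=O)C1(C)C | intermediate
16 | (1R,5S)-2-methoxy-8,8-dimethyl-7-methylidene-1-(3-methylbut-2-en-1-yl)bicyclo[3.3.1]non-2-ene-4,9-dione | C=C1C[C@@H]2C(=O)[C@@](CC=C(C)C)(C(OC)=CC2=O)C1(C)C | intermediate
17 | (1R,5S,7S)-7-(hydroxymethyl)-2-methoxy-8,8-dimethyl-1-(3-methylbut-2-en-1-yl)bicyclo[3.3.1]non-2-ene-4,9-dione (CH2OH endo) | OC[C@H]1C[C@@H]2C(=O)[C@@](CC=C(C)C)(C(OC)=CC2=O)C1(C)C | intermediate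
18 | (1R,5S,7S)-2-methoxy-8,8-dimethyl-1-(3-methylbut-2-en-1-yl)-4,9-dioxobicyclo[3.3.1]non-2-ene-7-carbaldehyde (CHO endo) | O=C[C@H]1C[C@@H]2C(=O)[C@@](CC=C(C)C)(C(OC)=CC2=O)C1(C)C | intermediate
19 | (1R,5S,7R)-2-methoxy-8,8-dimethyl-1-(3-methylbut-2-en-1-yl)-4,9-dioxobicyclo[3.3.1]non-2-ene-7-carbaldehyde (CHO exo) | O=C[C@@H]1C[C@@H]2C(=O)[C@@](CC=C(C)C)(C(OC)=CC2=O)C1(C)C | intermediate
20 | (1R,5S,7R)-7-(hydroxymethyl)-2-methoxy-8,8-dimethyl-1-(3-methylbut-2-en-1-yl)bicyclo[3.3.1]non-2-ene-4,9-dione (CH2OH exo) | OC[C@@H]1C[C@@H]2C(=O)[C@@](CC=C(C)C)(C(OC)=CC2=O)C1(C)C | intermediate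
21 | (1R,5S,7R)-7-(iodomethyl)-2-methoxy-8,8-dimethyl-1-(3-methylbut-2-en-1-yl)bicyclo[3.3.1]non-2-ene-4,9-dione | IC[C@@H]1C[C@@H]2C(=O)[C@@](CC=C(C)C)(C(OC)=CC2=O)C1(C)C | intermediate
22 | 6-methylhept-5-en-1-yne | CC(C)=CCCC#C | starting material
23 | [(1E)-2,6-dimethylhepta-1,5-dien-1-yl]dimethylalane | CC(C)=CCC/C(C)=C/[Al](C)C | intermediate
24 | (1E)-1-iodo-2,6-dimethylhepta-1,5-diene | CC(C)=CCC/C(C)=C/I | intermediate
25 | iodo{[(1R,5S,7R)-2-methoxy-8,8-dimethyl-1-(3-methylbut-2-en-1-yl)-4,9-dioxobicyclo[3.3.1]non-2-en-7-yl]methyl}zinc | I[Zn]C[C@@H]1C[C@@H]2C(=O)[C@@](CC=C(C)C)(C(OC)=CC2=O)C1(C)C | intermediate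
26 | (1R,5S,7R)-7-[(2E)-3,7-dimethylocta-2,6-dien-1-yl]-2-methoxy-8,8-dimethyl-1-(3-methylbut-2-en-1-yl)bicyclo[3.3.1]non-2-ene-4,9-dione | CC(C)=CCC/C(C)=C/C[C@@H]1C[C@@H]2C(=O)[C@@](CC=C(C)C)(C(OC)=CC2=O)C1(C)C | intermediate
27 | (1R,5S,7R)-7-[(2E)-3,7-dimethylocta-2,6-dien-1-yl]-2-methoxy-8,8-dimethyl-1,5-bis(3-methylbut-2-en-1-yl)bicyclo[3.3.1]non-2-ene-4,9-dione | CC(C)=CCC/C(C)=C/C[C@@H]1C[C@]2(CC=C(C)C)C(=O)[C@@](CC=C(C)C)(C(OC)=CC2=O)C1(C)C | intermediate
28 | 3,4-dihydroxybenzoic acid | O=C(O)c1ccc(O)c(O)c1 | starting material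
29 | tert-butyldimethylsilyl 3,4-bis(tert-butyldimethylsilyloxy)benzoate | CC(C)(C)[Si](C)(C)OC(=O)c1ccc(O[Si](C)(C)C(C)(C)C)c(O[Si](C)(C)C(C)(C)C)c1 | intermediate
30 | 3,4-bis(tert-butyldimethylsilyloxy)benzoic acid | O=C(O)c1ccc(O[Si](C)(C)C(C)(C)C)c(O[Si](C)(C)C(C)(C)C)c1 | intermediate
31 | 3,4-bis(tert-butyldimethylsilyloxy)benzoyl chloride | O=C(Cl)c1ccc(O[Si](C)(C)C(C)(C)C)c(O[Si](C)(C)C(C)(C)C)c1 | intermediate
32 | (1R,5R,7R)-3-[3,4-bis(tert-butyldimethylsilyloxy)benzoyl]-7-[(2E)-3,7-dimethylocta-2,6-dien-1-yl]-2-methoxy-8,8-dimethyl-1,5-bis(3-methylbut-2-en-1-yl)bicyclo[3.3.1]non-2-ene-4,9-dione | CC(C)=CCC/C(C)=C/C[C@@H]1C[C@]2(CC=C(C)C)C(=O)[C@@](CC=C(C)C)(C(OC)=C(C(=O)c3ccc(O[Si](C)(C)C(C)(C)C)c(O[Si](C)(C)C(C)(C)C)c3)C2=O)C1(C)C | intermediate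
33 | (1R,5R,7R)-3-(3,4-dihydroxybenzoyl)-7-[(2E)-3,7-dimethylocta-2,6-dien-1-yl]-2-methoxy-8,8-dimethyl-1,5-bis(3-methylbut-2-en-1-yl)bicyclo[3.3.1]non-2-ene-4,9-dione | CC(C)=CCC/C(C)=C/C[C@@H]1C[C@]2(CC=C(C)C)C(=O)[C@@](CC=C(C)C)(C(OC)=C(C(=O)c3ccc(O)c(O)c3)C2=O)C1(C)C | intermediate
34 | oblongifolin B, (1S,5S,7R)-3-(3,4-dihydroxybenzoyl)-7-[(2E)-3,7-dimethylocta-2,6-dien-1-yl]-4-hydroxy-8,8-dimethyl-1,5-bis(3-methylbut-2-en-1-yl)bicyclo[3.3.1]non-3-ene-2,9-dione | CC(C)=CCC/C(C)=C/C[C@@H]1C[C@]2(CC=C(C)C)C(=O)[C@@](CC=C(C)C)(C(=O)C(C(=O)c3ccc(O)c(O)c3)=C2O)C1(C)C | target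

## Step count and least certain steps

Total: 22 steps. Longest linear sequence: 19 steps from 1 (steps 1–14, 16, 17, 20, 21, 22). Steps 15, 18 and 19 prepare 24 and 31.

**Step 7 (key step).** The most likely failure is poor discrimination between the two enantiotopic enol ethers, because the diazo ketone carbene carries only hydrogen as its second substituent and binds copper through a single point. Loss of material through carbene addition to the prenyl alkene, insertion into its allylic C–H bonds or ylide formation at a methoxy oxygen is the second risk. The fallback makes the carbene more rigid with a second acceptor; it sets out from 9 and returns to the route at 14. The lithium enolate of 9 (LiN(SiMe3)2, 2 equiv) is C-sulfonylated with 2,4,6-trimethylbenzenesulfonyl fluoride to give β-keto sulfone F1. Regitz diazo transfer (4-acetamidobenzenesulfonyl azide, Et3N, MeCN) gives the α-diazo-β-keto sulfone F2. Cyclopropanation under the conditions of step 7, with the (S,S) ligand for this sulfone, gives the C6-sulfonyl tricycle F3, and the conditions of step 8 open it to the C6-sulfonyl diketone F4. SmI2 (THF/MeOH, −78 °C) then removes the sulfonyl group reductively and gives 14.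

**Step 4.** Removal of the C1–H bond may be slow because C1 already carries a tertiary substituent, and the anion may be alkylated at a ring terminus instead of the central carbon, since the wanted bond creates two adjacent fully substituted carbons. O-Alkylation of the alkoxide is a minor risk. The fallback postpones the gem-dimethyl group until after the key step; it sets out from 1 and returns at 12. Acid 1 with MeLi gives arylacetone F5, and Birch reduction as in step 3 gives dienyl alcohol F6. Lithiation and alkylation with 7 as in step 4 now take place next to a CH2 group and give F7, and Dess–Martin oxidation gives ketone F8. Kinetic deprotonation on the methyl side, followed by the two-stage diazo transfer of step 6, gives diazo ketone F9. The cyclopropanation of step 7 gives tricycle F10. Exhaustive methylation at C8 (KN(SiMe3)2, excess MeI; the cyclopropane carbon C6 cannot be enolised) then gives 12.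

**Step 8.** The likely failures are exchange or hydrolysis of the C2 enol ether under the Lewis-acidic conditions, and a slow opening because the C6–C9 bond overlaps poorly with the C7 carbonyl in the fused five-membered ring. The fallback gives up the enol ether and reaches the C4 oxygen by polar chemistry; it sets out from 12 and returns at 15, and so also replaces step 9. Aqueous HCl in THF opens the cyclopropane and hydrolyses both methyl ethers to trione F11. IBX (DMSO, 70 °C) dehydrogenates only the C2 ketone, because the β carbon of the C7 ketone is the bridgehead C5, and gives enedione F12. Nucleophilic epoxidation (t-BuOOH, DBU) gives epoxy ketone F13, and Pd(PPh3)4 with 1,2-bis(diphenylphosphino)ethane (toluene, 80 °C; zerovalent palladium) isomerises it to the enolised 2,4-dione F14. O-Methylation (Me3SiCHN2, MeOH) gives 15 together with its regioisomer F15, which is separated and hydrolysed back to F14.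

**Step 9.** Hydrogen abstraction from the allylic positions of the prenyl group may compete with abstraction at C4, and the peroxide may go on to oxidise the product. The fallback sets out from 14 and returns at 15: hydrolysis of the enol ether (oxalic acid, wet THF) gives F11, and the detour described for step 8 is then followed unchanged through F12, F13 and F14; no further compound is made.

**Step 17.** Deprotonation may take place at the vinyl position C3 instead of the bridgehead C5, or the bridgehead anion may be alkylated sluggishly. The fallback blocks C3; it sets out from 26 and returns at 27. Lithium 2,2,6,6-tetramethylpiperidide in the presence of Me3SiCl silylates C3 to give F16. LDA and 7 then alkylate the only remaining acidic position, C5, to give F17, and Bu4NF removes the silyl group to give 27.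

## Further compounds

F1 | step 7 | 3-[2,6-dimethoxy-1-(3-methylbut-2-en-1-yl)cyclohexa-2,5-dien-1-yl]-3-methyl-1-(2,4,6-trimethylbenzenesulfonyl)butan-2-one | COC1=CCC=C(OC)C1(CC=C(C)C)C(C)(C)C(=O)CS(=O)(=O)c1c(C)cc(C)cc1C
F2 | step 7 | 1-diazo-3-[2,6-dimethoxy-1-(3-methylbut-2-en-1-yl)cyclohexa-2,5-dien-1-yl]-3-methyl-1-(2,4,6-trimethylbenzenesulfonyl)butan-2-one | COC1=CCC=C(OC)C1(CC=C(C)C)C(C)(C)C(=O)C(=[N+]=[N-])S(=O)(=O)c1c(C)cc(C)cc1C
F3 | step 7 | 1,5-dimethoxy-7,7-dimethyl-6-(3-methylbut-2-en-1-yl)-9-(2,4,6-trimethylbenzenesulfonyl)tricyclo[4.3.0.0(2,9)]non-4-en-8-one (ring configuration as in 12) | COC1=CC[C@@H]2[C@]3(S(=O)(=O)c4c(C)cc(C)cc4C)C(=O)C(C)(C)[C@@]1(CC=C(C)C)[C@]23OC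
F4 | step 7 | 2-methoxy-8,8-dimethyl-1-(3-methylbut-2-en-1-yl)-6-(2,4,6-trimethylbenzenesulfonyl)bicyclo[3.3.1]non-2-ene-7,9-dione (C1 and C5 as in 14, C6 epimers) | O=C1C(S(=O)(=O)c3c(C)cc(C)cc3C)[C@@H]2C(=O)[C@@](CC=C(C)C)(C(OC)=CC2)C1(C)C
F5 | step 4 | 1-(2,6-dimethoxyphenyl)propan-2-one | COc1cccc(OC)c1CC(C)=O
F6 | step 4 | 1-(2,6-dimethoxycyclohexa-2,5-dien-1-yl)propan-2-ol (racemic) | COC1=CCC=C(OC)C1CC(C)O
F7 | step 4 | 1-[2,6-dimethoxy-1-(3-methylbut-2-en-1-yl)cyclohexa-2,5-dien-1-yl]propan-2-ol (racemic) | COC1=CCC=C(OC)C1(CC=C(C)C)CC(C)O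
F8 | step 4 | 1-[2,6-dimethoxy-1-(3-methylbut-2-en-1-yl)cyclohexa-2,5-dien-1-yl]propan-2-one | COC1=CCC=C(OC)C1(CC=C(C)C)CC(C)=O
F9 | step 4 | 1-diazo-3-[2,6-dimethoxy-1-(3-methylbut-2-en-1-yl)cyclohexa-2,5-dien-1-yl]propan-2-one | COC1=CCC=C(OC)C1(CC=C(C)C)CC(=O)C=[N+]=[N-]
F10 | step 4 | 1,5-dimethoxy-6-(3-methylbut-2-en-1-yl)tricyclo[4.3.0.0(2,9)]non-4-en-8-one (configuration as in 12) | COC1=CC[C@@H]2[C@@H]3C(=O)C[C@@]1(CC=C(C)C)[C@]23OC
F11 | step 8 | (1R,5R)-8,8-dimethyl-1-(3-methylbut-2-en-1-yl)bicyclo[3.3.1]nonane-2,7,9-trione | O=C1C[C@@H]2C(=O)[C@@](CC=C(C)C)(C(=O)CC2)C1(C)C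
F12 | step 8 | (1R,5S)-8,8-dimethyl-1-(3-methylbut-2-en-1-yl)bicyclo[3.3.1]non-3-ene-2,7,9-trione | O=C1C[C@@H]2C(=O)[C@@](CC=C(C)C)(C(=O)C=C2)C1(C)C
F13 | step 8 | 3,4-epoxy-8,8-dimethyl-1-(3-methylbut-2-en-1-yl)bicyclo[3.3.1]nonane-2,7,9-trione (bridgeheads as in F11, epoxide face not assigned) | O=C1C[C@@H]2C(=O)[C@@](CC=C(C)C)(C(=O)C3OC32)C1(C)C
F14 | step 8 | 4-hydroxy-8,8-dimethyl-1-(3-methylbut-2-en-1-yl)bicyclo[3.3.1]non-3-ene-2,7,9-trione (bridgeheads as in 15) | O=C1C[C@@H]2C(=O)[C@@](CC=C(C)C)(C(=O)C=C2O)C1(C)C
F15 | step 8 | 4-methoxy-8,8-dimethyl-1-(3-methylbut-2-en-1-yl)bicyclo[3.3.1]non-3-ene-2,7,9-trione (bridgeheads as in 15) | O=C1C[C@@H]2C(=O)[C@@](CC=C(C)C)(C(=O)C=C2OC)C1(C)C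
F0 | step 9 | none | none
F16 | step 17 | 7-[(2E)-3,7-dimethylocta-2,6-dien-1-yl]-2-methoxy-8,8-dimethyl-1-(3-methylbut-2-en-1-yl)-3-(trimethylsilyl)bicyclo[3.3.1]non-2-ene-4,9-dione (configuration as in 26) | CC(C)=CCC/C(C)=C/C[C@@H]1C[C@@H]2C(=O)[C@@](CC=C(C)C)(C(OC)=C([Si](C)(C)C)C2=O)C1(C)C
F17 | step 17 | 7-[(2E)-3,7-dimethylocta-2,6-dien-1-yl]-2-methoxy-8,8-dimethyl-1,5-bis(3-methylbut-2-en-1-yl)-3-(trimethylsilyl)bicyclo[3.3.1]non-2-ene-4,9-dione (configuration as in 27) | CC(C)=CCC/C(C)=C/C[C@@H]1C[C@]2(CC=C(C)C)C(=O)[C@@](CC=C(C)C)(C(OC)=C([Si](C)(C)C)C2=O)C1(C)C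
A1 | alternative 1 | 3-(3-methylbut-2-en-1-yl)-2-[tri(propan-2-yl)silyloxy]buta-1,3-diene | C=C(CC=C(C)C)C(=C)O[Si](C(C)C)(C(C)C)C(C)C
A2 | alternative 1 | 3-(3-methylbut-2-enoyl)-1,3-oxazolidin-2-one | CC(C)=CC(=O)N1CCOC1=O
A3 | alternative 1 | 3-{[(1R)-2,2-dimethyl-5-(3-methylbut-2-en-1-yl)-4-[tri(propan-2-yl)silyloxy]cyclohex-4-en-1-yl]carbonyl}-1,3-oxazolidin-2-one | O=C(N2CCOC2=O)[C@@H]1CC(CC=C(C)C)=C(O[Si](C(C)C)(C(C)C)C(C)C)CC1(C)C
A4 | alternative 2 | (4aS)-5-methoxy-4a,8-bis(3-methylbut-2-en-1-yl)-3-(propan-2-ylidene)-2,3,4,4a-tetrahydro-7H-chromen-7-one | COC1=CC(=O)C(CC=C(C)C)=C2OCC(=C(C)C)C[C@@]12CC=C(C)C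
A5 | alternative 2 | (1R,5S)-4-methoxy-8,8-dimethyl-7-methylidene-1,5-bis(3-methylbut-2-en-1-yl)bicyclo[3.3.1]non-3-ene-2,9-dione | C=C1C[C@]2(CC=C(C)C)C(=O)[C@@](CC=C(C)C)(C(=O)C=C2OC)C1(C)C
A6 | alternative 3 | [3,4-bis(tert-butyldimethylsilyloxy)phenyl][2,4,6-trihydroxy-3,5-bis(3-methylbut-2-en-1-yl)phenyl]methanone | CC(C)=CCc1c(O)c(CC=C(C)C)c(O)c(C(=O)c2ccc(O[Si](C)(C)C(C)(C)C)c(O[Si](C)(C)C(C)(C)C)c2)c1O
A7 | alternative 3 | 3-formyl-2-methylbut-3-en-2-yl acetate | CC(=O)OC(C)(C)C(=C)C=O
A8 | alternative 3 | (1S,5S,7R)-3-[3,4-bis(tert-butyldimethylsilyloxy)benzoyl]-4-hydroxy-8,8-dimethyl-1,5-bis(3-methylbut-2-en-1-yl)-2,9-dioxobicyclo[3.3.1]non-3-ene-7-carbaldehyde | O=C[C@@H]1C[C@]2(CC=C(C)C)C(=O)[C@@](CC=C(C)C)(C(=O)C(C(=O)c3ccc(O[Si](C)(C)C(C)(C)C)c(O[Si](C)(C)C(C)(C)C)c3)=C2O)C1(C)C
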